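## The problem

Target 16 is a benzophenone in which the substituted ring (ring A) carries six different neighbours. With C1 as the benzoyl-bearing carbon, C2 has a free hydroxyl, C3 a 3-methylbut-2-enyl (prenyl) group, C4 a methoxy group, C5 a second prenyl group and C6 a second methoxy group. There is no stereocentre and no ring fusion, so the difficulty is regiochemical: six contiguous substituents must be placed, and three oxygens must be told apart, one free and two methylated. Building the pattern by substitution on a preformed trioxygenated benzene would need two C-prenylations and one acylation on a crowded, very electron-rich ring, where O- versus C-alkylation and over-alkylation are hard to control. The prenyl groups are the fragile part: next to a phenol they cyclise to chromans or add HX under Brønsted or Lewis acid, and they do not tolerate oxidants, so strongly acidic steps late in the route should be avoided. The ortho-hydroxy ketone helps: the C2 hydroxyl is hydrogen-bonded to the carbonyl and is thereby distinguished from an oxygen at C4. The enabling feature is the strict alternation of oxygen-bearing ring atoms (C2, C4, C6) and carbon-bearing ones (C1, C3, C5). C6–C1 with the benzoyl carbon, extended to C5, has the skeleton and oxidation pattern of a benzoylacetone enol ether prenylated at its terminal carbon, and C2–C3–C4 that of prenylmalonic acid. The ring can therefore be closed from two acyclic 1,3-difunctional pieces in which every substituent is already present.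

## Retrosynthesis

**16 to 15.** The O–CH3 bond at C4 is cut first, leading to (2,4-dihydroxy-6-methoxy-3,5-bis(3-methylbut-2-enyl)phenyl)(phenyl)methanone 15. This cut is preferred to removing the C6 methyl group or both methyl groups, because the two hydroxyls of 15 differ sharply. The C2 hydroxyl is chelated to the ketone. The C4 hydroxyl is para to the ketone, free and more acidic. The forward reaction must methylate once, at a hydroxyl flanked by two prenyl groups, under weakly basic conditions.

**15 to 7 and 13.** The ring bonds C4–C5 and C1–C2 are cut. This divides 15 into the silyl dienol ether 7 (C1, C6, C5 with the benzoyl group, the C6 methoxy group and the C5 prenyl group) and 2-(3-methylbut-2-enyl)propanedioyl dichloride 13 (C2, C3, C4 with the C3 prenyl group).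
- The neighbouring (3+3) division, rotated by one ring atom, would need an unsymmetrical, doubly prenylated 3-oxoglutaric electrophile and would leave open which end reacts first.
- Here the electrophile is symmetric, so no orientation problem arises.
- The benzoyl group is the activating group of the nucleophile and needs no separate introduction.
- The C6 oxygen enters already methylated, which blocks the oxygen that would otherwise compete with carbon in the ring closure.
- A hexasubstituted arene is reduced to two acyclic pieces, each three steps from bulk chemicals.
- The forward reaction must acylate the diene terminus before the internal carbon, and close through carbon, not oxygen.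

**7 to 5 to 4 to 1 and 2.** The O–Si bond of 7 is cut, giving (E)-3-methoxy-7-methyl-1-phenylocta-2,6-dien-1-one 5. Enone 5 has acidic hydrogens only at the γ-methylene, so enolisation can go only one way. Cutting the enol O–CH3 bond of 5 gives 7-methyl-1-phenyloct-6-ene-1,3-dione 4. The forward step must etherify the aliphatic carbonyl and not the benzoyl one, which the higher electrophilicity of the non-conjugated ketone should secure. Cutting the C4–C5 bond of 4 leads to 1-phenylbutane-1,3-dione 1 and 1-bromo-3-methylbut-2-ene 2. The forward reaction is alkylation of the diketone dianion at its terminal carbon. This is preferred to alkylating after etherification because its regiochemistry is not in doubt.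

**13 to 12 to 10 to 8 and 2.** The two C–Cl bonds of 13 are traced to the diacid 12, its ester 10, and then, by cutting the bond between the malonate carbon and the prenyl CH2, to diethyl propanedioate 8 and the same bromide 2. One allylic halide thus supplies both prenyl groups of 16, each by an enolate alkylation under basic conditions. The forward sequence must avoid acid and heat at the diacid and dichloride stage.

## Roads not taken

**Alternative 1:** The ring is cut into a four-carbon and a two-carbon unit, both from one alkoxyalkyne, 1-methoxy-5-methylhex-4-en-1-yne A1.
- Forward key step: a (2+2) addition of A1 to a ketene equivalent would give 3-methoxy-2-(3-methylbut-2-enyl)cyclobut-2-en-1-one A2. Heating A2 with a second portion of A1 should start the Danheiser benzannulation: ring opening of A2 to a vinylketene, (2+2) addition to the electron-rich alkyne, a second opening and a six-electron closure, ending in 3,5-dimethoxy-2,4-bis(3-methylbut-2-enyl)phenol A3.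
- Merits: the polarity of the ynol ether fixes the positions of four substituents, and the cascade needs neither acid nor base. A3 already has both methyl ethers and the single free hydroxyl in their final places. In this respect it is better than the chosen plan, which must differentiate two hydroxyls in its last step.
- Weak points: A3 has no benzoyl group. Its one free ring position is ortho to the hydroxyl, and acylating it means Friedel–Crafts or Fries conditions on a phenol with an ortho prenyl group, the setting for chroman formation. The acid-free detour (protection, ring metalation, acylation, deprotection) costs about three steps. A1 is a volatile, acid-sensitive ynol ether needed twice over.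
- Comparison: against the better oxygen pattern of A3, the chosen plan has the benzoyl group present from the first step, bench-stable fragments and a step count that is no higher.

**Alternative 2:** Both aryl–CH2 bonds are cut and traced back to O-allyl groups.
- Forward key step: (2,6-dihydroxy-4-methoxyphenyl)(phenyl)methanone A4 would be etherified on both hydroxyls with 1,1-dimethylallyl groups to give (4-methoxy-2,6-bis(2-methylbut-3-en-2-yloxy)phenyl)(phenyl)methanone A5. Heating A5 should move each tertiary allyl group from oxygen to the adjacent free ring carbon with allylic inversion (aromatic Claisen rearrangement), giving (2,6-dihydroxy-4-methoxy-3,5-bis(3-methylbut-2-enyl)phenyl)(phenyl)methanone A6. Monomethylation of one of its two equivalent hydroxyls would give 16.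
- Merits: every step has close precedent and the aromatic core is not built but bought or made classically. The final methylation limits itself, because the remaining hydroxyl becomes chelated once the first is capped. On precedent this road is safer than the chosen plan, whose ring-forming step is untested.
- Weak points: the two hydroxyls of A4 flank the ketone, are hindered and hydrogen-bonded, and must each take a tertiary alkyl group. That normally goes through the propargylic ethers and a twofold semihydrogenation, with C-alkylation and chromene formation as side paths. At the rearrangement temperature the liberated ortho-prenyl phenols can close to chromans.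
- Comparison: the sequence from A4 is about as long as the whole chosen route, and A4 itself must first be made. The chosen plan is convergent, has no tertiary ether and no hydrogenation, and introduces both prenyl groups by enolate alkylation.

**Alternative 3:** One ring bond between C1 and an oxygenated ortho carbon is cut, as in the biosynthesis. This leads to the open-chain ester methyl 2,4-bis(3-methylbut-2-enyl)-3,5,7-trioxo-7-phenylheptanoate A7.
- Forward key step: under magnesium alkoxide conditions the methylene between the two ketones nearest the phenyl group should attack the ester carbon (Claisen condensation). Enolisation then gives phenyl(2,4,6-trihydroxy-3,5-bis(3-methylbut-2-enyl)phenyl)methanone A8. Twofold methylation, which normally stops before the chelated hydroxyl, would complete 16.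
- Merits: the whole carbon skeleton is in place before cyclisation. The end game, exhaustive methylation of the non-chelated hydroxyls, is more robust than the single selective methylation of the chosen plan.
- Weak points: A7 is a labile, multiply enolised chain with three acidic positions. Its prenyl groups must sit on C2 and C4 and not on C6, so they have to come in on the building blocks, and the chain must be assembled by crossed acylations of hindered partners. The chain can also close by aldol condensation to a resorcylate-type ring or by lactonisation to a 4-hydroxypyran-2-one. How the two branch points affect this competition is unknown.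
- Comparison: the chosen plan uses the same polarity but divides the chain into two stable halves, and it methylates the oxygen that would open the pyranone path. It pays for this with the harder last step.

Key step: step 7

Assumption: the geometry of the two enol double bonds of 7 is of no consequence, because both are consumed in the annulation. Compound 7 is drawn as the (1Z,3Z) isomer expected from chelation-controlled γ-deprotonation, and a mixture of geometric isomers would be used as such.

## Route

Step 1
Reactants: 1 1-phenylbutane-1,3-dione (benzoylacetone); 2 1-bromo-3-methylbut-2-ene (prenyl bromide)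
Product: 4 7-methyl-1-phenyloct-6-ene-1,3-dione, via benzoylacetone dilithium dianion 3 (not isolated)
Conditions: LiN(iPr)2 (2.2 equiv), THF, 0 °C; then 2 (1.0 equiv), 0 °C to rt; 1 M HCl quench at 0 °C
Reagents that add atoms: none
Why: Alkylation of a β-diketone dianion: the second deprotonation takes place at the methyl group, and this terminal carbanion, the more basic and more reactive site, is alkylated by the allylic bromide in an SN2 reaction while the central enolate stays untouched.

Step 2
Reactants: 4 7-methyl-1-phenyloct-6-ene-1,3-dione
Product: 5 (E)-3-methoxy-7-methyl-1-phenylocta-2,6-dien-1-one
Conditions: HC(OMe)3 (3 equiv), TsOH·H2O (5 mol%), MeOH, rt; then Et3N, evaporation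
Reagents that add atoms: trimethyl orthoformate, COC(OC)OC; methanol, CO
Why: Acid-catalysed enol etherification (ketalisation, then loss of methanol) of an aroylacetone: the aliphatic carbonyl, not deactivated by conjugation with the phenyl ring, should be the one ketalised, as when aroylacetones condense with amines. Elimination gives the E β-methoxy enone conjugated with the benzoyl group, and the orthoformate removes the water.

Step 3
Reactants: 5 (E)-3-methoxy-7-methyl-1-phenylocta-2,6-dien-1-one
Product: 7 (1Z,3Z)-3-methoxy-7-methyl-1-phenyl-1-(trimethylsilyloxy)octa-1,3,6-triene, via lithium dienolate 6 (not isolated)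
Conditions: LiN(iPr)2 (1.1 equiv), THF, −78 °C; then Me3SiCl (1.3 equiv), −78 to 0 °C; evaporation, pentane, filtration under argon; used at once
Reagents that add atoms: chlorotrimethylsilane, C[Si](C)(C)Cl
Why: γ-Deprotonation and O-silylation of a β-alkoxy enone that has no α′-hydrogen, the way 1,3-dialkoxy-1-silyloxybutadienes are made from β-alkoxycrotonates. In the E enone the C4 methylene lies syn to the carbonyl, so the lithium amide bound to the carbonyl oxygen is delivered to it.

Step 4
Reactants: 8 diethyl propanedioate (diethyl malonate); 2 1-bromo-3-methylbut-2-ene
Product: 10 diethyl 2-(3-methylbut-2-enyl)propanedioate, via diethyl sodiomalonate 9 (not isolated)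
Conditions: 8 (1.2 equiv), NaH (1.1 equiv), THF, 0 °C; then 2 (1.0 equiv), 0 °C to rt
Reagents that add atoms: none
Why: Malonic ester alkylation with a reactive allylic bromide (SN2); the small excess of malonate suppresses dialkylation.

Step 5
Reactants: 10 diethyl 2-(3-methylbut-2-enyl)propanedioate
Product: 12 2-(3-methylbut-2-enyl)propanedioic acid, via dipotassium 2-(3-methylbut-2-enyl)propanedioate 11 (not isolated)
Conditions: KOH (2.5 equiv), EtOH/H2O, rt; then 2 M HCl, 0 °C, to pH 1; extraction, evaporation below 30 °C
Reagents that add atoms: potassium hydroxide, [K+].[OH-]
Why: Saponification of a malonic diester; acidification and isolation in the cold avoid decarboxylation of the malonic acid and acid-induced hydration of the alkene.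

Step 6
Reactants: 12 2-(3-methylbut-2-enyl)propanedioic acid
Product: 13 2-(3-methylbut-2-enyl)propanedioyl dichloride
Conditions: (COCl)2 (2.5 equiv), DMF (cat.), CH2Cl2, 0 °C to rt; evaporation; used directly
Reagents that add atoms: oxalyl chloride, O=C(Cl)C(=O)Cl
Why: Acid chloride formation through the chloroiminium species from DMF and oxalyl chloride at or below room temperature, conditions under which trisubstituted alkenes in aliphatic acids are normally kept; the by-products are gases.

Step 7
Reactants: 7 (1Z,3Z)-3-methoxy-7-methyl-1-phenyl-1-(trimethylsilyloxy)octa-1,3,6-triene; 13 2-(3-methylbut-2-enyl)propanedioyl dichloride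
Product: 15 (2,4-dihydroxy-6-methoxy-3,5-bis(3-methylbut-2-enyl)phenyl)(phenyl)methanone, via acyclic keto acid chloride 14 (not isolated)
Conditions: 13 (1.05 equiv) added slowly to 7, CH2Cl2 (0.05 M), −78 to 0 °C; then Et3N (1.5 equiv), 0 °C to rt; aq. NaH2PO4 work-up
Reagents that add atoms: none
Why: Proposed new method: diene 7 should react as a vinylogous Mukaiyama-type nucleophile at its terminal carbon, which is activated directly by the methoxy group and through the diene by the silyloxy group, with one acyl chloride of 13; loss of chlorotrimethylsilane restores the β-methoxy enone and gives 14 (future bond C4–C5). Triethylamine then takes HCl from 14, by enolisation of the doubly activated CH between the new ketone and the enol ether or by acylketene formation, and the α-carbon of the push-pull enol ether attacks the second acyl carbon in a 6-(enolendo)-exo-trig C-acylation (bond C1–C2). Two enolisations of the resulting cyclohexadienone give the arene 15. The closest known reactions are the uncatalysed terminal acylation of 1,3-dioxygenated silyl dienol ethers by acid chlorides and the Effenberger cyclisation, in which malonyl dichloride acylates both α-carbons of a methyl enol ether; the vinylogous, aromatising variant with a monosubstituted malonyl dichloride has not been described. No stereocentre is created, since the two of 14 vanish on aromatisation. The step needs terminal before internal acylation and carbon before oxygen closure. The first is secured by the higher nucleophilicity and accessibility of the diene terminus; the second by the methyl group on the enol oxygen next to the nucleophilic carbon, the oxygen that leads to pyranones when it is silylated, so that the only oxygen closure left is an eight-membered one through the benzoyl oxygen. The methoxy group of 7 becomes the C6 methoxy group, and the two acyl carbons of 13 become C2–OH and C4–OH.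

Step 8
Reactants: 15 (2,4-dihydroxy-6-methoxy-3,5-bis(3-methylbut-2-enyl)phenyl)(phenyl)methanone
Product: 16 (2-hydroxy-4,6-dimethoxy-3,5-bis(3-methylbut-2-enyl)phenyl)(phenyl)methanone
Conditions: MeI (1.1 equiv), K2CO3 (1.1 equiv), acetone, rt
Reagents that add atoms: iodomethane, CI
Why: Williamson O-methylation under weak-base control: the C4 hydroxyl, para to the carbonyl, is the more acidic and is free, whereas the C2 hydroxyl is held in a six-membered hydrogen bond to the benzoyl oxygen and should not react with one equivalent of reagent, as in the selective 4-O-methylation of 2,4-dihydroxyaryl ketones.

## Compound list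

1 | 1-phenylbutane-1,3-dione (benzoylacetone) | CC(=O)CC(=O)c1ccccc1 | starting material
2 | 1-bromo-3-methylbut-2-ene (prenyl bromide) | CC(C)=CCBr | starting material
3 | dilithium (Z)-1-phenylbuta-1,3-diene-1,3-diolate (benzoylacetone dianion; formed in the flask, not isolated) | [Li+].[Li+].C=C([O-])/C=C(\[O-])c1ccccc1 | intermediate
4 | 7-methyl-1-phenyloct-6-ene-1,3-dione | CC(C)=CCCC(=O)CC(=O)c1ccccc1 | intermediate
5 | (E)-3-methoxy-7-methyl-1-phenylocta-2,6-dien-1-one | CO/C(CCC=C(C)C)=C/C(=O)c1ccccc1 | intermediate
6 | lithium (1Z,3Z)-3-methoxy-7-methyl-1-phenylocta-1,3,6-trien-1-olate (formed in the flask, not isolated) | [Li+].[O-]/C(c1ccccc1)=C\C(OC)=C\CC=C(C)C | intermediate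
7 | (1Z,3Z)-3-methoxy-7-methyl-1-phenyl-1-(trimethylsilyloxy)octa-1,3,6-triene | C[Si](C)(C)O/C(c1ccccc1)=C\C(OC)=C\CC=C(C)C | intermediate
8 | diethyl propanedioate (diethyl malonate) | CCOC(=O)CC(=O)OCC | starting material
9 | diethyl sodiomalonate (sodium enolate of 8; formed in the flask, not isolated) | [Na+].CCOC(=O)[CH-]C(=O)OCC | intermediate
10 | diethyl 2-(3-methylbut-2-enyl)propanedioate | CCOC(=O)C(CC=C(C)C)C(=O)OCC | intermediate
11 | dipotassium 2-(3-methylbut-2-enyl)propanedioate (formed in the flask, not isolated) | [K+].[K+].CC(C)=CCC(C(=O)[O-])C(=O)[O-] | intermediate
12 | 2-(3-methylbut-2-enyl)propanedioic acid | CC(C)=CCC(C(=O)O)C(=O)O | intermediate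
13 | 2-(3-methylbut-2-enyl)propanedioyl dichloride | CC(C)=CCC(C(=O)Cl)C(=O)Cl | intermediate
14 | (E)-5-methoxy-2,4-bis(3-methylbut-2-enyl)-3,7-dioxo-7-phenylhept-5-enoyl chloride (mixture of diastereomers; formed in the flask, not isolated) | CC(C)=CCC(C(=O)Cl)C(=O)C(CC=C(C)C)/C(OC)=C\C(=O)c1ccccc1 | intermediate
15 | (2,4-dihydroxy-6-methoxy-3,5-bis(3-methylbut-2-enyl)phenyl)(phenyl)methanone | COc1c(CC=C(C)C)c(O)c(CC=C(C)C)c(O)c1C(=O)c1ccccc1 | intermediate
16 | (2-hydroxy-4,6-dimethoxy-3,5-bis(3-methylbut-2-enyl)phenyl)(phenyl)methanone | COc1c(CC=C(C)C)c(O)c(C(=O)c2ccccc2)c(OC)c1CC=C(C)C | target

## Step count and risks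

Total step count: 8. Longest linear sequence: 5 steps (1 to 4 to 5 to 7 to 15 to 16; the malonate branch 8 to 10 to 12 to 13 to 15 to 16 is equally long).

**Step 7 (key step, the one step without direct precedent).**
- What may go wrong: first acylation at the internal carbon or at oxygen of the diene; loss of HCl from 14 followed by intermolecular reaction of the acylketene or enolate faster than ring closure (oligomerisation); acid-induced attack on the prenyl groups before the base is added.
- Fallback (known reaction types, ring closure in two operations): it sets out from 10 and 7 and returns at 15.
  - Half-saponification of 10 (KOH, 1.0 equiv, EtOH, rt) should give 2-(ethoxycarbonyl)-5-methylhex-4-enoic acid F1.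
  - (COCl)2 and catalytic DMF convert it to ethyl 2-(chlorocarbonyl)-5-methylhex-4-enoate F2.
  - Terminal acylation of 7 with F2 (CH2Cl2, −78 °C to rt), the established reaction of silyl dienol ethers with simple acid chlorides, should give ethyl (E)-5-methoxy-2,4-bis(3-methylbut-2-enyl)-3,7-dioxo-7-phenylhept-5-enoate F3.
  - NaOMe in MeOH then closes the ring by intramolecular Claisen condensation with aromatisation, the mode by which 3,5,7-tricarbonyl esters give acylphloroglucinols, to 15. With methoxide any alkoxide exchange at the enol ether is degenerate, and the methyl ether still blocks lactonisation.

**Step 2.**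
- What may go wrong: etherification at the benzoyl carbonyl or formation of both regioisomers; acid-catalysed addition of methanol to the trisubstituted alkene.
- Fallback (order of the two operations reversed): it sets out from 1 and returns at 5.
  - The same orthoformate conditions applied to 1, which has no alkene and whose isomers can be separated at this simple stage, give (E)-3-methoxy-1-phenylbut-2-en-1-one F4.
  - Its lithium dienolate (LiN(iPr)2, THF, −78 °C) is alkylated with 2 at the γ-carbon, as dienolates of β-alkoxy enones without α′-hydrogens are, to give 5.

**Step 3.**
- What may go wrong: incomplete γ-deprotonation or attack of the base at the carbonyl; hydrolytic loss of the trimethylsilyl group during isolation.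
- Fallback (soft enolisation to a sturdier silyl ether): it sets out from 5 and returns at 15.
  - tBuMe2SiOTf and Et3N in CH2Cl2 at 0 °C should give tert-butyl{[(1Z,3Z)-3-methoxy-7-methyl-1-phenylocta-1,3,6-trien-1-yl]oxy}dimethylsilane F5.
  - F5 can be purified and is taken with 13 through the conditions of step 7 to 15.

**Step 6.**
- What may go wrong: addition of the liberated HCl to the prenyl double bond; loss of HCl or CO2 from the monosubstituted malonyl system (ketene formation, decarboxylation).
- Fallback (neutral, HCl-free activation through the silyl ester): it sets out from 12 and returns at 13.
  - Hexamethyldisilazane converts 12 into bis(trimethylsilyl) 2-(3-methylbut-2-enyl)propanedioate F6.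
  - (COCl)2 with catalytic DMF in CH2Cl2 at 0 °C turns F6 into 13 with only chlorotrimethylsilane and gases as by-products.

**Step 8.**
- What may go wrong: slow reaction at the hydroxyl flanked by two prenyl groups, leading to methylation of the chelated hydroxyl as well; C-methylation with dearomatisation.
- Fallback (exhaustive methylation, then chelation-directed demethylation): it sets out from 15 and returns at 16.
  - NaH and excess MeI in DMF give (2,4,6-trimethoxy-3,5-bis(3-methylbut-2-enyl)phenyl)(phenyl)methanone F7.
  - MgI2·OEt2 (or BCl3 at −78 °C) removes one methyl group ortho to the carbonyl. The two ortho methoxy groups of F7 are equivalent by symmetry, so either cleavage gives 16.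

Further compounds

F1 | step 7 | 2-(ethoxycarbonyl)-5-methylhex-4-enoic acid (racemic) | CCOC(=O)C(CC=C(C)C)C(=O)O
F2 | step 7 | ethyl 2-(chlorocarbonyl)-5-methylhex-4-enoate (racemic) | CCOC(=O)C(CC=C(C)C)C(=O)Cl
F3 | step 7 | ethyl (E)-5-methoxy-2,4-bis(3-methylbut-2-enyl)-3,7-dioxo-7-phenylhept-5-enoate (mixture of diastereomers) | CCOC(=O)C(CC=C(C)C)C(=O)C(CC=C(C)C)/C(OC)=C\C(=O)c1ccccc1
F4 | step 2 | (E)-3-methoxy-1-phenylbut-2-en-1-one | CO/C(C)=C/C(=O)c1ccccc1
F5 | step 3 | tert-butyl{[(1Z,3Z)-3-methoxy-7-methyl-1-phenylocta-1,3,6-trien-1-yl]oxy}dimethylsilane | CC(C)(C)[Si](C)(C)O/C(c1ccccc1)=C\C(OC)=C\CC=C(C)C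
F6 | step 6 | bis(trimethylsilyl) 2-(3-methylbut-2-enyl)propanedioate | CC(C)=CCC(C(=O)O[Si](C)(C)C)C(=O)O[Si](C)(C)C
F7 | step 8 | (2,4,6-trimethoxy-3,5-bis(3-methylbut-2-enyl)phenyl)(phenyl)methanone | COc1c(CC=C(C)C)c(OC)c(C(=O)c2ccccc2)c(OC)c1CC=C(C)C
A1 | alternative 1 | 1-methoxy-5-methylhex-4-en-1-yne | COC#CCC=C(C)C
A2 | alternative 1 | 3-methoxy-2-(3-methylbut-2-enyl)cyclobut-2-en-1-one | COC1=C(CC=C(C)C)C(=O)C1
A3 | alternative 1 | 3,5-dimethoxy-2,4-bis(3-methylbut-2-enyl)phenol | COc1cc(O)c(CC=C(C)C)c(OC)c1CC=C(C)C
A4 | alternative 2 | (2,6-dihydroxy-4-methoxyphenyl)(phenyl)methanone | COc1cc(O)c(C(=O)c2ccccc2)c(O)c1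
A5 | alternative 2 | (4-methoxy-2,6-bis(2-methylbut-3-en-2-yloxy)phenyl)(phenyl)methanone | COc1cc(OC(C)(C)C=C)c(C(=O)c2ccccc2)c(OC(C)(C)C=C)c1
A6 | alternative 2 | (2,6-dihydroxy-4-methoxy-3,5-bis(3-methylbut-2-enyl)phenyl)(phenyl)methanone | COc1c(CC=C(C)C)c(O)c(C(=O)c2ccccc2)c(O)c1CC=C(C)C
A7 | alternative 3 | methyl 2,4-bis(3-methylbut-2-enyl)-3,5,7-trioxo-7-phenylheptanoate (mixture of stereoisomers and tautomers) | COC(=O)C(CC=C(C)C)C(=O)C(CC=C(C)C)C(=O)CC(=O)c1ccccc1
A8 | alternative 3 | phenyl(2,4,6-trihydroxy-3,5-bis(3-methylbut-2-enyl)phenyl)methanone | O=C(c1ccccc1)c1c(O)c(CC=C(C)C)c(O)c(CC=C(C)C)c1O
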